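**Retrosynthetic overview**
- The target's acetate comes from the free side-chain alcohol; the 3-hydroxy-1,4-quinone ring comes from a 2-alkyl-1-naphthol by para-oxidation, epoxidation and epoxide-to-enol isomerisation, so the OH can only end up next to the alkyl group.
- The 2-alkyl-1-naphthol comes from dehydrogenation of a 2-alkyl-1-tetralone; the alkyl group is attached at C2 by a lithium-enolate aldol of 5,7,8-trimethoxy-1-tetralone with (S)-2-silyloxypropanal, followed by removal of the aldol oxygen (dehydration, hydrogenation).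
- The stereocentre is bought with ethyl (S)-lactate, and no later step breaks a bond to it.
- The tetralone comes from a Haworth sequence on 1,2,4-trimethoxybenzene (succinoylation, ketone reduction, ring closure).
- Ring order: the trimethoxybenzene ring is bought; the second ring is closed by Friedel–Crafts acylation (step 3), aromatised (step 9) and oxidised to the hydroxyquinone (steps 10–12).

Assumption: LDA solution, Eaton's reagent and Fremy's salt are bought as such, and aldehyde 8 is used crude directly after it is made.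

**Route**

Step 1
Reactants: 1 1,2,4-trimethoxybenzene; 2 succinic anhydride
Product: 3 4-oxo-4-(2,4,5-trimethoxyphenyl)butanoic acid
Conditions: AlCl3 (2.5 equiv), CH2Cl2/PhNO2, 0 °C to rt; ice/HCl
Reagents that add atoms: none
Why: Friedel–Crafts acylation goes to C5 of the arene (para to one OMe, ortho to another), by far the most nucleophilic site, and stops after one acylation because the ketone–AlCl3 complex is deactivated.

Step 2
Reactants: 3 4-oxo-4-(2,4,5-trimethoxyphenyl)butanoic acid
Product: 4 4-(2,4,5-trimethoxyphenyl)butanoic acid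
Conditions: Et3SiH (3 equiv), TFA, rt to 50 °C
Reagents that add atoms: none
Why: Ionic hydrogenation reduces the electron-rich aryl ketone to CH2 through a stabilised benzylic cation and leaves the carboxylic acid untouched.

Step 3
Reactants: 4 4-(2,4,5-trimethoxyphenyl)butanoic acid
Product: 5 5,7,8-trimethoxy-3,4-dihydronaphthalen-1(2H)-one
Conditions: Eaton's reagent (P2O5/MeSO3H), rt
Reagents that add atoms: none
Why: Intramolecular Friedel–Crafts acylation (Haworth ring closure) can only occur at the single free position ortho to the chain, which is activated by the adjacent OMe, so one tetralone forms.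

Step 4
Reactants: 6 ethyl (S)-lactate
Product: 7 ethyl (2S)-2-(tert-butyldimethylsilyloxy)propanoate
Conditions: TBSCl, imidazole, DMF, 0 °C to rt
Reagents that add atoms: tert-butyldimethylsilyl chloride (TBSCl), CC(C)(C)[Si](C)(C)Cl
Why: O-Silylation of the alcohol breaks no bond at the stereocentre, so the (S) configuration of the lactate is carried over.

Step 5
Reactants: 7 ethyl (2S)-2-(tert-butyldimethylsilyloxy)propanoate
Product: 8 (2S)-2-(tert-butyldimethylsilyloxy)propanal
Conditions: DIBAL-H (1.05 equiv), CH2Cl2, −78 °C; MeOH then aq. Rochelle salt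
Reagents that add atoms: none
Why: Partial ester reduction with DIBAL-H at −78 °C stops at the aldehyde oxidation level under non-basic conditions that do not enolise the α-stereocentre.

Step 6
Reactants: 5 5,7,8-trimethoxy-3,4-dihydronaphthalen-1(2H)-one; 8 (2S)-2-(tert-butyldimethylsilyloxy)propanal
Product: 10 2-[(2S)-2-(tert-butyldimethylsilyloxy)-1-hydroxypropyl]-5,7,8-trimethoxy-3,4-dihydronaphthalen-1(2H)-one (diastereomer mixture at C2/C1'), via lithium enolate 9 (not isolated)
Conditions: LDA (1.1 equiv), THF, −78 °C; then 8, −78 °C; sat. aq. NH4Cl at −78 °C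
Reagents that add atoms: none
Why: Directed aldol addition of the preformed lithium enolate (only one enolisable position) to the aldehyde at −78 °C is faster than proton transfer, so the lactate-derived (S) centre is kept; the two new stereocentres are erased later.

Step 7
Reactants: 10 aldol adduct
Product: 12 (2E)-2-[(2S)-2-(tert-butyldimethylsilyloxy)propylidene]-5,7,8-trimethoxy-3,4-dihydronaphthalen-1(2H)-one, via mesylate 11 (not isolated)
Conditions: MsCl, Et3N, CH2Cl2, 0 °C; then DBU, 0 °C
Reagents that add atoms: none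
Why: Aldol dehydration by mesylation and E1cB elimination through the acidic C2–H gives the conjugated enone at 0 °C, where the γ-hydrogen at the (S) centre is not removed.

Step 8
Reactants: 12 exocyclic enone
Product: 13 2-[(2S)-2-(tert-butyldimethylsilyloxy)propyl]-5,7,8-trimethoxy-3,4-dihydronaphthalen-1(2H)-one (C2 epimers)
Conditions: H2 (1 atm), 10% Pd/C, EtOAc, rt, stopped after 1 equiv H2
Reagents that add atoms: none
Why: Catalytic hydrogenation saturates the conjugated C=C much faster than it reduces the electron-rich aryl ketone or cleaves the silyl ether, and the (S) carbinol centre is not involved.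

Step 9
Reactants: 13 2-alkyl-1-tetralone
Product: 16 2-[(2S)-2-(tert-butyldimethylsilyloxy)propyl]-5,7,8-trimethoxynaphthalen-1-ol, via trimethylsilyl enol ether 14 (not isolated), via 4H-naphthalenone tautomer 15 (not isolated)
Conditions: TMSOTf, Et3N, CH2Cl2, 0 °C; then Pd(OAc)2 (1.1 equiv), MeCN, rt
Reagents that add atoms: none
Why: Soft enolisation gives the only possible silyl enol ether, and Saegusa–Ito oxidation (syn β-hydride elimination into the ring) gives a dienone that tautomerises irreversibly to the naphthol under neutral conditions that spare the silyl ether and the (S) centre.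

Step 10
Reactants: 16 2-alkyl-1-naphthol
Product: 17 2-[(2S)-2-(tert-butyldimethylsilyloxy)propyl]-5,7,8-trimethoxynaphthalene-1,4-dione
Conditions: Fremy's salt (2.5 equiv), aq. KH2PO4, acetone/H2O, rt
Reagents that add atoms: potassium nitrosodisulfonate (Fremy's salt), [K+].[K+].[O]N(S(=O)(=O)[O-])S(=O)(=O)[O-]
Why: Teuber oxidation converts the naphthol to its aryloxyl radical, which is oxygenated at the free para position C4, so only the 1,4-quinone forms and the methyl ethers of the other ring are not attacked by this phenol-selective oxidant.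

Step 11
Reactants: 17 2-alkyl-1,4-naphthoquinone
Product: 18 2,3-epoxide of 17 (2-alkyl-2,3-epoxy-2,3-dihydro-5,7,8-trimethoxynaphthalene-1,4-dione; epoxide diastereomers)
Conditions: 30% H2O2, Na2CO3 (cat.), THF/H2O, 0 °C
Reagents that add atoms: hydrogen peroxide, OO
Why: Weitz–Scheffer nucleophilic epoxidation adds hydroperoxide anion to the electron-poor quinone C2=C3 bond within minutes at 0 °C; the epoxide stereochemistry is irrelevant because both carbons become sp2 again.

Step 12
Reactants: 18 quinone epoxide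
Product: 19 2-[(2S)-2-(tert-butyldimethylsilyloxy)propyl]-3-hydroxy-5,7,8-trimethoxynaphthalene-1,4-dione
Conditions: 1 M NaOH, THF, 0 °C to rt; then 1 M HCl
Reagents that add atoms: none
Why: Base-induced isomerisation of an α,β-epoxy ketone to its enolised 1,2-dione removes the C3–H (the only hydrogen on the oxirane, α to C4=O) and opens the ring by E1cB, so the oxygen stays on C3 and the vinylogous carboxylate is the thermodynamic sink.

Step 13
Reactants: 19 silyl-protected hydroxyquinone
Product: 20 3-hydroxy-2-[(2S)-2-hydroxypropyl]-5,7,8-trimethoxynaphthalene-1,4-dione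
Conditions: 48% aq. HF, MeCN, 0 °C to rt
Reagents that add atoms: none
Why: Fluoride-driven desilylation cleaves only the Si–O bond under mildly acidic conditions in which the hydroxyquinone is stable, so the C–O bond at the stereocentre is untouched.

Step 14
Reactants: 20 hydroxyquinone alcohol
Product: 22 (2S)-1-(3-hydroxy-5,7,8-trimethoxy-1,4-dioxo-1,4-dihydronaphthalen-2-yl)propan-2-yl acetate (target), via diacetate 21 (not isolated)
Conditions: Ac2O, pyridine, DMAP (cat.), CH2Cl2, 0 °C to rt; then sat. aq. NaHCO3/THF, rt; 1 M HCl to pH 3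
Reagents that add atoms: acetic anhydride, CC(=O)OC(C)=O
Why: Exhaustive acetylation followed by chemoselective hydrolysis works because the quinonyl acetate is a vinylogous mixed anhydride cleaved by bicarbonate, whereas the secondary alkyl acetate is inert, and the (S) configuration is retained since no bond to the stereocentre is broken.

**Compound list**

1 | 1,2,4-trimethoxybenzene | COc1ccc(OC)c(OC)c1 | starting material
2 | succinic anhydride | O=C1CCC(=O)O1 | starting material
3 | 4-oxo-4-(2,4,5-trimethoxyphenyl)butanoic acid | COc1cc(OC)c(C(=O)CCC(=O)O)cc1OC | intermediate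
4 | 4-(2,4,5-trimethoxyphenyl)butanoic acid | COc1cc(OC)c(CCCC(=O)O)cc1OC | intermediate
5 | 5,7,8-trimethoxy-3,4-dihydronaphthalen-1(2H)-one | O=C1CCCc2c(OC)cc(OC)c(OC)c12 | intermediate
6 | ethyl (S)-lactate | C[C@H](O)C(=O)OCC | starting material
7 | ethyl (2S)-2-(tert-butyldimethylsilyloxy)propanoate | C[C@H](O[Si](C)(C)C(C)(C)C)C(=O)OCC | intermediate
8 | (2S)-2-(tert-butyldimethylsilyloxy)propanal | C[C@H](O[Si](C)(C)C(C)(C)C)C=O | intermediate
9 | lithium enolate of 5 (lithium 5,7,8-trimethoxy-3,4-dihydronaphthalen-1-olate) | [Li]OC1=CCCc2c(OC)cc(OC)c(OC)c12 | intermediate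
10 | 2-[(2S)-2-(tert-butyldimethylsilyloxy)-1-hydroxypropyl]-5,7,8-trimethoxy-3,4-dihydronaphthalen-1(2H)-one (mixture at C2 and C1') | C[C@H](O[Si](C)(C)C(C)(C)C)C(O)C1CCc2c(OC)cc(OC)c(OC)c2C1=O | intermediate
11 | methanesulfonate of 10 (mixture at C2 and C1') | C[C@H](O[Si](C)(C)C(C)(C)C)C(OS(C)(=O)=O)C1CCc2c(OC)cc(OC)c(OC)c2C1=O | intermediate
12 | (2E)-2-[(2S)-2-(tert-butyldimethylsilyloxy)propylidene]-5,7,8-trimethoxy-3,4-dihydronaphthalen-1(2H)-one | C[C@H](O[Si](C)(C)C(C)(C)C)/C=C1/C(=O)c2c(OC)c(OC)cc(OC)c2CC1 | intermediate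
13 | 2-[(2S)-2-(tert-butyldimethylsilyloxy)propyl]-5,7,8-trimethoxy-3,4-dihydronaphthalen-1(2H)-one (C2 epimers) | C[C@H](O[Si](C)(C)C(C)(C)C)CC1CCc2c(OC)cc(OC)c(OC)c2C1=O | intermediate
14 | 1-trimethylsilyl enol ether of 13 | C[C@H](O[Si](C)(C)C(C)(C)C)CC1=C(O[Si](C)(C)C)c2c(OC)c(OC)cc(OC)c2CC1 | intermediate
15 | 2-[(2S)-2-(tert-butyldimethylsilyloxy)propyl]-5,7,8-trimethoxynaphthalen-1(4H)-one | C[C@H](O[Si](C)(C)C(C)(C)C)CC1=CCc2c(OC)cc(OC)c(OC)c2C1=O | intermediate
16 | 2-[(2S)-2-(tert-butyldimethylsilyloxy)propyl]-5,7,8-trimethoxynaphthalen-1-ol | C[C@H](O[Si](C)(C)C(C)(C)C)Cc1ccc2c(OC)cc(OC)c(OC)c2c1O | intermediate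
17 | 2-[(2S)-2-(tert-butyldimethylsilyloxy)propyl]-5,7,8-trimethoxynaphthalene-1,4-dione | C[C@H](O[Si](C)(C)C(C)(C)C)CC1=CC(=O)c2c(OC)cc(OC)c(OC)c2C1=O | intermediate
18 | 2,3-epoxide of 17 (epoxide diastereomers) | C[C@H](O[Si](C)(C)C(C)(C)C)CC12OC1C(=O)c3c(OC)cc(OC)c(OC)c3C2=O | intermediate
19 | 2-[(2S)-2-(tert-butyldimethylsilyloxy)propyl]-3-hydroxy-5,7,8-trimethoxynaphthalene-1,4-dione | C[C@H](O[Si](C)(C)C(C)(C)C)CC1=C(O)C(=O)c2c(OC)cc(OC)c(OC)c2C1=O | intermediate
20 | 3-hydroxy-2-[(2S)-2-hydroxypropyl]-5,7,8-trimethoxynaphthalene-1,4-dione | C[C@H](O)CC1=C(O)C(=O)c2c(OC)cc(OC)c(OC)c2C1=O | intermediate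
21 | (2S)-1-(3-acetoxy-5,7,8-trimethoxy-1,4-dioxo-1,4-dihydronaphthalen-2-yl)propan-2-yl acetate | C[C@H](OC(C)=O)CC1=C(OC(C)=O)C(=O)c2c(OC)cc(OC)c(OC)c2C1=O | intermediate
22 | (2S)-1-(3-hydroxy-5,7,8-trimethoxy-1,4-dioxo-1,4-dihydronaphthalen-2-yl)propan-2-yl acetate | C[C@H](OC(C)=O)CC1=C(O)C(=O)c2c(OC)cc(OC)c(OC)c2C1=O | target

**Step count and risks**

Total steps: 14. Longest linear sequence: 12 steps (1, 2, 3, 6, 7, 8, 9, 10, 11, 12, 13, 14 from 1,2,4-trimethoxybenzene); the aldehyde branch (steps 4 and 5) has 2 steps.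

Most likely to fail:

- **Step 9 (Saegusa aromatisation).** β-Hydride elimination may go into the side chain and return enone 12, or the electron-rich naphthol may be oxidised further. The fallback sets out from tetralone 5 and aromatises before the side chain is attached. 10% Pd/C in refluxing triglyme under a nitrogen sweep gives 5,7,8-trimethoxynaphthalen-1-ol F2. EtMgBr in Et2O, then exchange to CH2Cl2, gives bromomagnesium 5,7,8-trimethoxynaphthalen-1-olate F3. This adds to aldehyde 8 at rt exclusively at the ortho carbon through a magnesium chelate (aldol-type C-hydroxyalkylation of the phenolate), giving 2-[(2S)-2-(tert-butyldimethylsilyloxy)-1-hydroxypropyl]-5,7,8-trimethoxynaphthalen-1-ol F4. Hydrogenolysis of the benzylic C–OH (H2, Pd/C, EtOAc) gives naphthol 16, where the route is rejoined; steps 6 to 9 are replaced.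

- **Step 12 (base isomerisation of the epoxide).** Hydroxide may instead attack a carbonyl and contract the ring. The fallback sets out from quinone 17 and uses the acid-mediated isomerisation with the side chain already acetylated, because a free or silylated 2-hydroxypropyl chain would cyclise onto the quinone in strong acid. Aqueous HF in MeCN gives 2-[(2S)-2-hydroxypropyl]-5,7,8-trimethoxynaphthalene-1,4-dione F5. Ac2O in pyridine gives (2S)-1-(5,7,8-trimethoxy-1,4-dioxo-1,4-dihydronaphthalen-2-yl)propan-2-yl acetate F6. H2O2 and Na2CO3 in THF/H2O at 0 °C for a few minutes give the 2,3-epoxide of F6 F7. Dissolving this in concentrated H2SO4 at 0 °C for 10 min and pouring onto ice gives target 22 directly; steps 11 to 14 are replaced.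

- **Step 7 (mesylation and E1cB).** The hindered carbinol may mesylate slowly, and DBU could begin to remove the γ-hydrogen of enone 12, which would erode the stereocentre. The fallback sets out from aldol 10 and removes the hydroxyl by a radical path that never forms the enone. 1,1'-Thiocarbonyldiimidazole with DMAP in DCE at 60 °C gives the O-(imidazol-1-ylthiocarbonyl) derivative of 10 F1. Bu3SnH and AIBN in toluene at 90 °C (Barton–McCombie) give tetralone 13, where the route is rejoined; compound 12 and step 8 are skipped.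

**Further compounds**

F1 | step 7 | O-{(2S)-2-(tert-butyldimethylsilyloxy)-1-(5,7,8-trimethoxy-1-oxo-1,2,3,4-tetrahydronaphthalen-2-yl)propyl} 1H-imidazole-1-carbothioate | C[C@H](O[Si](C)(C)C(C)(C)C)C(OC(=S)n1ccnc1)C1CCc2c(OC)cc(OC)c(OC)c2C1=O
F2 | step 9 | 5,7,8-trimethoxynaphthalen-1-ol | COc1cc(OC)c2cccc(O)c2c1OC
F3 | step 9 | bromomagnesium 5,7,8-trimethoxynaphthalen-1-olate | COc1cc(OC)c2cccc(O[Mg]Br)c2c1OC
F4 | step 9 | 2-[(2S)-2-(tert-butyldimethylsilyloxy)-1-hydroxypropyl]-5,7,8-trimethoxynaphthalen-1-ol | C[C@H](O[Si](C)(C)C(C)(C)C)C(O)c1ccc2c(OC)cc(OC)c(OC)c2c1O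
F5 | step 12 | 2-[(2S)-2-hydroxypropyl]-5,7,8-trimethoxynaphthalene-1,4-dione | C[C@H](O)CC1=CC(=O)c2c(OC)cc(OC)c(OC)c2C1=O
F6 | step 12 | (2S)-1-(5,7,8-trimethoxy-1,4-dioxo-1,4-dihydronaphthalen-2-yl)propan-2-yl acetate | C[C@H](OC(C)=O)CC1=CC(=O)c2c(OC)cc(OC)c(OC)c2C1=O
F7 | step 12 | 2,3-epoxide of F6 | C[C@H](OC(C)=O)CC12OC1C(=O)c3c(OC)cc(OC)c(OC)c3C2=O
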